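## Analysis of the target

Broussoflavonol G is a flavonol: a chromen-4-one whose ring A (C4a to C8a) is fused to the pyranone ring C (O1, C2, C3, C4), with ring B on C2 and a hydroxyl on C3. Ring A carries hydroxyls at C5 and C7 and a 3-methylbut-2-enyl (prenyl) group at C8; ring B carries prenyl groups at C2' and C3' and a catechol at C4' and C5', so that only C6 and C6' bear hydrogen. The molecule has no stereocentre and no stereogenic double bond, so the whole problem is one of regiochemistry and functional-group tolerance. The sensitive groups are the three trisubstituted alkenes, which acid closes onto a free ortho hydroxyl and which do not survive electrophilic oxidants, halogenating agents or hydrogenation, and the catechol and 3-hydroxypyranone, which air oxidizes in base. Two features make the synthesis hard: C6 and C8 of a phloroglucinol-type ring A differ only through the way ring C is closed, so that 6- and 8-prenyl isomers tend to form together, and ring B is pentasubstituted with two adjacent prenyl groups, one of which (C2') flanks the bond to C2. The strategy rests on C8a, which carries O1 and lies between C8 (prenyl) and C4a (acyl carbon C4), while the oxygens at C5 and C7 are both meta to it. A fluorine on that carbon makes its two neighbours the most acidic positions of the arene and later serves as the leaving group that O1 replaces.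

## Retrosynthetic reasoning

**Protecting groups (26 from 25 from 24).** The last two operations cut only O–CH2 and O–Si bonds. Target 26 comes from tris(methoxymethyl) ether 25 by acid, and 25 from bis(silyl) ether 24 by fluoride. In this order the catechol and the 3-hydroxyl are set free only in acid, where they are not oxidized. All five hydroxyls stay masked through the organometallic and enolate steps, and the ring-A silyl ethers have a second duty explained below.

**Ring C (24 from 22), the key disconnection.** Classical flavone syntheses cut O1–C2 and close the ring by cyclodehydration onto a ring-A phenol. Here that cut is ambiguous: the ring-A ketone would have two ortho oxygens, and which one becomes O1 decides whether the prenyl group ends at C8 or C6. The cut is therefore made at O1–C8a. The ring oxygen then comes from the diketone, and the arene carries a leaving group on one carbon only. In the forward direction the oxygen of enolate 23, formed from diketone 22, must displace fluoride from C8a. One bond then closes ring C and fixes the prenyl position.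

**Diketone (22 from 21 from 11 and 19).** The 2-alkoxy-1,3-diketone is cut between the central carbon (C3) and the ring-B carbonyl carbon (C2). The cut is made at the aldehyde oxidation level: enolate 20, formed from ketone 11, adds to aldehyde 19 to give aldol 21, which is oxidized to 22. Acylation at the ester oxidation level would save a step. It was not chosen because the acyl carbon is flanked by the C2' prenyl group and would need excess strong base and warming, under which fluoride could be displaced or silyl groups lost without control. The aldehyde is more electrophilic and is what the ring-B synthesis delivers. The two stereocentres of 21 are without consequence.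

**Ring A (11 from 9 and 3; 9 from 5 and 6; 5 from 4).** The bonds cut are C4–C4a and C8–CH2, both at carbons that flank the C–F carbon. Each is formed by deprotonation beside fluorine and trapping, first with prenyl bromide 6 (through aryllithium 7 and arylcopper 8) and then with amide 3 (through aryllithium 10). The prenyl group goes in first because the ketone would not survive a second metalation. The phenols of 4 are protected as bulky silyl ethers in 5 so that oxygen does not act as a metalation director. The position between the two oxygens (future C6) then becomes the least accessible one, whereas alkoxymethyl ethers would direct the base exactly there.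

**Ring B (19 from 16 and 17; 17 from 6; 16 from 15, 14, 13, 12).** Both aryl–CH2 bonds at C2' and C3' are cut and formed by a twofold cross-coupling of dibromide 16 with organozinc 17, which is made in the flask from 6; two equivalents are consumed, one for each C–Br bond. The bromine atoms mark positions that electrophilic substitution of 12 reaches by itself. The methyl ether of 13 is exchanged for methoxymethyl groups (14, 15) before any alkene is present, because no demethylation tolerates prenyl groups. The aldehyde is masked as the dimethyl acetal in 16 because allylic zinc reagents add to aldehydes; the coupled acetal 18 is hydrolysed to 19 in the work-up.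

**Acyl donor (3 from 2 from 1).** The two-carbon unit C3–C4 with its oxygen comes from glycolate 1, protected (2) and converted into the N-methoxy-N-methylamide 3, which stops cleanly at the ketone.

## Alternatives that were turned down

Alternative 1: The disconnection is that of the two aryl–CH2 bonds at C2' and C3', taken as the centre of the plan. Dibromide A2, the dioxolane counterpart of 16, would be coupled twice with organozinc 17 under Pd(OAc)2 and a bulky dialkylbiarylphosphine to give A1.
- For: the bromine positions follow from simple aromatic substitution, the coupling is linear-selective, and ring B is complete in one operation.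
- Against: the plan puts its main step on the easier half of the molecule. After A1 the aldehyde must be unmasked beside two aryl methoxymethyl ethers, and ring C must then be made by a chalcone oxidation or a cyclodehydration. Both need a 2-hydroxyaryl ketone in which C8 is already told apart from C6, for which the plan has no answer. An ortho-substituted ring B also disfavours the oxidative chalcone route.
- Comparison: on ring B this alternative is as strong as the chosen route, which uses the same kind of coupling as a supporting step (step 10, with a dimethyl acetal that hydrolyses during work-up). The chosen strategy adds a ring-C closure that settles the C8 regiochemistry.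

Alternative 2: The disconnection is that of C2'–C3' and C1'–C6', building ring B from open chains by a Robinson annulation. Pyrrolidine enamine A4 would add to dienone A5 in conjugate fashion; hydrolysis and intramolecular aldol condensation would then close cyclohexenone A3.
- For: cheap acyclic precursors, no halogenation and no palladium; the two prenyl groups are placed by connectivity and not by aromatic substitution. On these points it is stronger than the chosen route.
- Against: A3 has one ring oxygen (future C5') and a methylene at the future C4'. Oxygenation there and dehydrogenation to the catechol must be done beside two trisubstituted alkenes, which are sensitive to the peracids and quinones such steps normally use. The two stereocentres of A3 are made only to be erased. The doubly allylic methylene of A5 invites isomerization into conjugation under amine conditions. After many steps only ring B exists.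
- Comparison: the chosen route reaches aldehyde 19 in five steps from 12 with both oxygens and the aldehyde oxidation level in place, and its single risky step also solves the ring-A problem.

Alternative 3: The disconnection is that of C7–C8 and C4a–C5, with ring A grown last. Pyranone A7 would be deprotonated at the side-chain methylene on C6 of the pyranone; the dienolate would be acylated there (future C8) by activated malonate A8, and a second acyl transfer to the pyranone carbon next to the carbonyl (future C4a) would close ring A to give A6.
- For: the C8 prenyl group is fixed by connectivity as firmly as in the chosen route. Ring A needs no protecting groups. A6 is identical with 25, one step from the target, so the silyl ethers and the fluoride step disappear, and two C–C bonds and a ring form in one operation. On these points it is as strong or stronger.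
- Against: aryl malonates of this kind acylate carbon thermally at high temperature, which is hard on three prenyl groups and three acetals. The first acylation may go to oxygen. The second must occur at a weakly nucleophilic carbon. There is no close analogy on a 3-alkoxy-2-arylpyranone. A7 itself needs a pyranone synthesis with ring B attached, so the saving is smaller than it looks, and the untested annulation would fall on the most advanced intermediate.
- Comparison: the chosen strategy offers a ring closure of a known type and keeps its uncertain metalations early, on cheap material.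

Key step: step 13

Remarks on the chemistry:
- 5-Bromovanillin (12), the monobromination product of vanillin, is taken as a commercial starting material.
- Compounds 21 and 22 are racemic and 21 is a mixture of diastereomers. This is without consequence, since both centres become trigonal in steps 12 and 13.
- Step 10 consumes two equivalents of prenyl bromide 6, one for each C–Br bond of 16; an excess is converted into the zinc reagent 17.

## Route

Step 1
Reactants: 1 methyl glycolate
Product: 2 methyl 2-(methoxymethoxy)acetate
Conditions: MeOCH2Cl, i-Pr2NEt, CH2Cl2, 0 °C → rt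
Reagents that add atoms: chloromethyl methyl ether, COCCl
Why: O-alkylation of the primary alcohol by the chloromethyl ether with a hindered amine base (methoxymethyl protection); the ester is untouched.

Step 2
Reactants: 2 methyl 2-(methoxymethoxy)acetate
Product: 3 N-methoxy-2-(methoxymethoxy)-N-methylacetamide
Conditions: MeNHOMe·HCl, i-PrMgCl, THF, −20 → 0 °C
Reagents that add atoms: N,O-dimethylhydroxylamine hydrochloride, CNOC.Cl
Why: Weinreb amide formation by aminolysis of the methyl ester with the magnesium amide made in the flask; the acetal-type ether is stable to the Grignard base.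

Step 3
Reactants: 4 5-fluororesorcinol
Product: 5 1-fluoro-3,5-bis(triisopropylsilyloxy)benzene
Conditions: i-Pr3SiCl, imidazole, DMF, rt
Reagents that add atoms: chlorotriisopropylsilane, CC(C)[Si](Cl)(C(C)C)C(C)C
Why: Silylation of both phenols; the bulky silyl ethers bind lithium poorly and screen C4 between them, so fluorine is left as the only metalation director.

Step 4
Reactants: 5 1-fluoro-3,5-bis(triisopropylsilyloxy)benzene; 6 1-bromo-3-methylbut-2-ene (prenyl bromide)
Product: 9 1-fluoro-2-(3-methylbut-2-enyl)-3,5-bis(triisopropylsilyloxy)benzene, via aryllithium 7 (not isolated), via arylcopper 8 (not isolated)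
Conditions: s-BuLi, THF, −78 °C; CuBr·SMe2, −78 °C; 6, −78 → 0 °C
Reagents that add atoms: none
Why: Fluorine-directed ortho-lithiation at one of the two equivalent positions beside fluorine, the position between the silyloxy groups being shielded. Transmetalation to copper before warming prevents loss of LiF to an aryne and silyl migration from O to C, and the arylcopper substitutes prenyl bromide at its primary carbon.

Step 5
Reactants: 9 1-fluoro-2-(3-methylbut-2-enyl)-3,5-bis(triisopropylsilyloxy)benzene; 3 N-methoxy-2-(methoxymethoxy)-N-methylacetamide
Product: 11 1-[2-fluoro-3-(3-methylbut-2-enyl)-4,6-bis(triisopropylsilyloxy)phenyl]-2-(methoxymethoxy)ethanone, via aryllithium 10 (not isolated)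
Conditions: s-BuLi, THF, −78 °C; 3, −78 → −50 °C; aq NH4Cl
Reagents that add atoms: none
Why: Second fluorine-directed ortho-lithiation at the only remaining position beside fluorine, followed by Weinreb ketone synthesis; the chelated tetrahedral adduct persists until work-up, so the ketone is neither attacked twice nor enolized by the aryllithium.

Step 6
Reactants: 12 3-bromo-4-hydroxy-5-methoxybenzaldehyde (5-bromovanillin)
Product: 13 2,3-dibromo-4-hydroxy-5-methoxybenzaldehyde
Conditions: Br2, Fe powder (cat.), NaOAc, AcOH, rt
Reagents that add atoms: bromine, BrBr
Why: Electrophilic aromatic bromination; with the position ortho to the hydroxyl occupied, the open position para to the methoxy group is the most activated, and the FeBr3 formed in the flask supplies the Lewis acid the deactivated ring needs.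

Step 7
Reactants: 13 2,3-dibromo-4-hydroxy-5-methoxybenzaldehyde
Product: 14 2,3-dibromo-4,5-dihydroxybenzaldehyde
Conditions: AlCl3, pyridine, CH2Cl2, reflux; 2 M HCl
Reagents that add atoms: none
Why: Lewis-acid demethylation selective for a methyl ether next to a free phenol: the phenol binds AlCl3 as its phenoxide, which chelates the neighbouring methoxy oxygen, and pyridine takes the methyl group; aryl bromides and the aldehyde are inert.

Step 8
Reactants: 14 2,3-dibromo-4,5-dihydroxybenzaldehyde
Product: 15 2,3-dibromo-4,5-bis(methoxymethoxy)benzaldehyde
Conditions: MeOCH2Cl, i-Pr2NEt, CH2Cl2, 0 °C → rt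
Reagents that add atoms: chloromethyl methyl ether, COCCl
Why: Twofold O-alkylation of the catechol (methoxymethyl protection); these ethers are stable to zinc reagents, enolates, carbonate and fluoride and fall only to acid at the end.

Step 9
Reactants: 15 2,3-dibromo-4,5-bis(methoxymethoxy)benzaldehyde
Product: 16 1,2-dibromo-3-(dimethoxymethyl)-5,6-bis(methoxymethoxy)benzene
Conditions: HC(OMe)3, MeOH, pyridinium p-toluenesulfonate (cat.), rt; Et3N
Reagents that add atoms: trimethyl orthoformate, COC(OC)OC
Why: Acid-catalysed acetalization with the orthoformate as water scavenger; the weak acid at room temperature leaves the aryl methoxymethyl ethers intact, and the acetal is needed because allylic zinc reagents add to aldehydes.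

Step 10
Reactants: 16 1,2-dibromo-3-(dimethoxymethyl)-5,6-bis(methoxymethoxy)benzene; 6 1-bromo-3-methylbut-2-ene (prenyl bromide)
Product: 19 2,3-bis(3-methylbut-2-enyl)-4,5-bis(methoxymethoxy)benzaldehyde, via prenylzinc bromide 17 (not isolated), via diprenyl acetal 18 (not isolated)
Conditions: 6 (3 equiv), Zn dust, LiCl, THF, 0 °C → rt; then 16, Pd(OAc)2 (cat.), CPhos (2-dicyclohexylphosphino-2',6'-bis(dimethylamino)biphenyl, cat.), THF, rt → 50 °C; 1 M HCl, THF, 0 °C
Reagents that add atoms: 1-bromo-3-methylbut-2-ene (second equivalent of 6), CC(C)=CCBr; water, O
Why: Twofold Negishi cross-coupling in which each of the two C–Br bonds of 16 takes one prenyl group from prenylzinc bromide 17, made from 6 and zinc, so that two equivalents of 6 end up in the product. With the bulky biarylphosphine the arylpalladium prenyl intermediate eliminates reductively from its primary terminus and gives the linear product. The aryl dimethyl acetal of 18 hydrolyses in the brief cold acid work-up far faster than the aryl methoxymethyl ethers.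

Step 11
Reactants: 11 1-[2-fluoro-3-(3-methylbut-2-enyl)-4,6-bis(triisopropylsilyloxy)phenyl]-2-(methoxymethoxy)ethanone; 19 2,3-bis(3-methylbut-2-enyl)-4,5-bis(methoxymethoxy)benzaldehyde
Product: 21 1-[2-fluoro-3-(3-methylbut-2-enyl)-4,6-bis(triisopropylsilyloxy)phenyl]-3-hydroxy-2-(methoxymethoxy)-3-[2,3-bis(3-methylbut-2-enyl)-4,5-bis(methoxymethoxy)phenyl]propan-1-one (racemic mixture of diastereomers), via lithium enolate 20 (not isolated)
Conditions: LiN(SiMe3)2, THF, −78 °C; 19, −78 °C; AcOH, −78 °C
Reagents that add atoms: none
Why: Aldol addition of the chelated lithium enolate of the alkoxy ketone to the aldehyde at low temperature, where the aryl fluoride is not touched; quenching cold prevents retro-aldol cleavage. The two new stereocentres are formed without control because both are removed in steps 12 and 13.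

Step 12
Reactants: 21 1-[2-fluoro-3-(3-methylbut-2-enyl)-4,6-bis(triisopropylsilyloxy)phenyl]-3-hydroxy-2-(methoxymethoxy)-3-[2,3-bis(3-methylbut-2-enyl)-4,5-bis(methoxymethoxy)phenyl]propan-1-one
Product: 22 1-[2-fluoro-3-(3-methylbut-2-enyl)-4,6-bis(triisopropylsilyloxy)phenyl]-2-(methoxymethoxy)-3-[2,3-bis(3-methylbut-2-enyl)-4,5-bis(methoxymethoxy)phenyl]propane-1,3-dione (racemic, central methine labile)
Conditions: Dess–Martin periodinane, NaHCO3, CH2Cl2, 0 °C → rt
Reagents that add atoms: none
Why: Dess–Martin oxidation of the secondary benzylic alcohol to the ketone; the buffered, near-stoichiometric hypervalent iodine oxidant leaves the prenyl alkenes, silyl ethers and acetals alone and is kept from oxidizing the central methine further.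

Step 13
Reactants: 22 1-[2-fluoro-3-(3-methylbut-2-enyl)-4,6-bis(triisopropylsilyloxy)phenyl]-2-(methoxymethoxy)-3-[2,3-bis(3-methylbut-2-enyl)-4,5-bis(methoxymethoxy)phenyl]propane-1,3-dione
Product: 24 2-[2,3-bis(3-methylbut-2-enyl)-4,5-bis(methoxymethoxy)phenyl]-3-(methoxymethoxy)-8-(3-methylbut-2-enyl)-5,7-bis(triisopropylsilyloxy)chromen-4-one, via potassium enolate 23 (not isolated)
Conditions: K2CO3 (dry, powdered), DMF, 4 Å molecular sieves, 60 °C, Ar
Reagents that add atoms: none
Why: K2CO3 removes the central methine proton of 22 to give potassium enolate 23; its oxygen on the ring-B side adds to C8a, the Meisenheimer-type anion is stabilized by the C4 carbonyl through C4a, and loss of fluoride forms O1–C8a. The closest known reaction type is the carbonate-mediated intramolecular SNAr cyclization of 1-(2-fluoroaryl)-1,3-diketones to chromones and flavones. Ring C closes by a six-membered addition–elimination that counts as 6-endo-trig with respect to the C4a=C8a bond of the vinylogous acyl fluoride, a favoured mode; no stereocentre is formed and the labile centre of 22 becomes trigonal. O-arylation has to win over C-arylation, and geometry secures it: the enolate oxygen reaches C8a through a six-membered transition state, whereas C3 would have to close a four-membered ring. The regiochemistry is fixed because C8a is the only carbon of ring A with a leaving group, so the prenyl group can only end at C8. The silyloxy groups at C5 and C7 are meta to C8a and place no charge on it, but they must stay until the ring has closed: a phenoxide on ring A would switch off the substitution, and a free O5 could condense with the ring-B carbonyl to a 5-fluoro-6-prenyl isomer. Dry heterogeneous K2CO3 in DMF is chosen for that reason, since the KF formed is almost insoluble there and aryl triisopropylsilyl ethers withstand it; silyl loss after closure would do no harm.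

Step 14
Reactants: 24 2-[2,3-bis(3-methylbut-2-enyl)-4,5-bis(methoxymethoxy)phenyl]-3-(methoxymethoxy)-8-(3-methylbut-2-enyl)-5,7-bis(triisopropylsilyloxy)chromen-4-one
Product: 25 5,7-dihydroxy-2-[2,3-bis(3-methylbut-2-enyl)-4,5-bis(methoxymethoxy)phenyl]-3-(methoxymethoxy)-8-(3-methylbut-2-enyl)chromen-4-one
Conditions: Bu4NF, AcOH, THF, 0 °C → rt
Reagents that add atoms: none
Why: Fluoride-mediated cleavage of the two aryl silyl ethers, driven by the Si–F bond and the phenoxide leaving groups; acetic acid buffers the phenoxides, and the acetals and alkenes are inert.

Step 15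
Reactants: 25 5,7-dihydroxy-2-[2,3-bis(3-methylbut-2-enyl)-4,5-bis(methoxymethoxy)phenyl]-3-(methoxymethoxy)-8-(3-methylbut-2-enyl)chromen-4-one
Product: 26 broussoflavonol G, 3,5,7-trihydroxy-2-[4,5-dihydroxy-2,3-bis(3-methylbut-2-enyl)phenyl]-8-(3-methylbut-2-enyl)chromen-4-one
Conditions: HCl (about 1.5 M) in MeOH, 40 °C, Ar
Reagents that add atoms: none
Why: Acid-catalysed methanolysis of the three methoxymethyl acetals; dilute acid at moderate temperature is used so that the prenyl groups are not closed onto neighbouring hydroxyls, and the oxidation-prone catechol and 3-hydroxyl are set free only in acid under argon.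

## Compound list

1 | methyl glycolate | COC(=O)CO | starting material
2 | methyl 2-(methoxymethoxy)acetate | COCOCC(=O)OC | intermediate
3 | N-methoxy-2-(methoxymethoxy)-N-methylacetamide | COCOCC(=O)N(C)OC | intermediate
4 | 5-fluororesorcinol | Oc1cc(O)cc(F)c1 | starting material
5 | 1-fluoro-3,5-bis(triisopropylsilyloxy)benzene | Fc1cc(O[Si](C(C)C)(C(C)C)C(C)C)cc(O[Si](C(C)C)(C(C)C)C(C)C)c1 | intermediate
6 | 1-bromo-3-methylbut-2-ene (prenyl bromide) | CC(C)=CCBr | starting material
7 | [2-fluoro-4,6-bis(triisopropylsilyloxy)phenyl]lithium (not isolated) | [Li]c1c(F)cc(O[Si](C(C)C)(C(C)C)C(C)C)cc1O[Si](C(C)C)(C(C)C)C(C)C | intermediate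
8 | [2-fluoro-4,6-bis(triisopropylsilyloxy)phenyl]copper (not isolated) | [Cu]c1c(F)cc(O[Si](C(C)C)(C(C)C)C(C)C)cc1O[Si](C(C)C)(C(C)C)C(C)C | intermediate
9 | 1-fluoro-2-(3-methylbut-2-enyl)-3,5-bis(triisopropylsilyloxy)benzene | CC(C)=CCc1c(F)cc(O[Si](C(C)C)(C(C)C)C(C)C)cc1O[Si](C(C)C)(C(C)C)C(C)C | intermediate
10 | [2-fluoro-3-(3-methylbut-2-enyl)-4,6-bis(triisopropylsilyloxy)phenyl]lithium (not isolated) | CC(C)=CCc1c(F)c([Li])c(O[Si](C(C)C)(C(C)C)C(C)C)cc1O[Si](C(C)C)(C(C)C)C(C)C | intermediate
11 | 1-[2-fluoro-3-(3-methylbut-2-enyl)-4,6-bis(triisopropylsilyloxy)phenyl]-2-(methoxymethoxy)ethanone | CC(C)=CCc1c(F)c(C(=O)COCOC)c(O[Si](C(C)C)(C(C)C)C(C)C)cc1O[Si](C(C)C)(C(C)C)C(C)C | intermediate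
12 | 3-bromo-4-hydroxy-5-methoxybenzaldehyde (5-bromovanillin) | COc1cc(C=O)cc(Br)c1O | starting material
13 | 2,3-dibromo-4-hydroxy-5-methoxybenzaldehyde | COc1cc(C=O)c(Br)c(Br)c1O | intermediate
14 | 2,3-dibromo-4,5-dihydroxybenzaldehyde | Oc1cc(C=O)c(Br)c(Br)c1O | intermediate
15 | 2,3-dibromo-4,5-bis(methoxymethoxy)benzaldehyde | COCOc1cc(C=O)c(Br)c(Br)c1OCOC | intermediate
16 | 1,2-dibromo-3-(dimethoxymethyl)-5,6-bis(methoxymethoxy)benzene | COCOc1cc(C(OC)OC)c(Br)c(Br)c1OCOC | intermediate
17 | 3-methylbut-2-enylzinc bromide (prenylzinc bromide, not isolated) | CC(C)=CC[Zn]Br | intermediate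
18 | 1-(dimethoxymethyl)-2,3-bis(3-methylbut-2-enyl)-4,5-bis(methoxymethoxy)benzene (not isolated) | COCOc1cc(C(OC)OC)c(CC=C(C)C)c(CC=C(C)C)c1OCOC | intermediate
19 | 2,3-bis(3-methylbut-2-enyl)-4,5-bis(methoxymethoxy)benzaldehyde | COCOc1cc(C=O)c(CC=C(C)C)c(CC=C(C)C)c1OCOC | intermediate
20 | lithium (Z)-enolate of 11, geometry presumed (not isolated) | CC(C)=CCc1c(F)c(/C(O[Li])=C/OCOC)c(O[Si](C(C)C)(C(C)C)C(C)C)cc1O[Si](C(C)C)(C(C)C)C(C)C | intermediate
21 | 1-[2-fluoro-3-(3-methylbut-2-enyl)-4,6-bis(triisopropylsilyloxy)phenyl]-3-hydroxy-2-(methoxymethoxy)-3-[2,3-bis(3-methylbut-2-enyl)-4,5-bis(methoxymethoxy)phenyl]propan-1-one (racemic mixture of diastereomers) | CC(C)=CCc1c(F)c(C(=O)C(OCOC)C(O)c2cc(OCOC)c(OCOC)c(CC=C(C)C)c2CC=C(C)C)c(O[Si](C(C)C)(C(C)C)C(C)C)cc1O[Si](C(C)C)(C(C)C)C(C)C | intermediate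
22 | 1-[2-fluoro-3-(3-methylbut-2-enyl)-4,6-bis(triisopropylsilyloxy)phenyl]-2-(methoxymethoxy)-3-[2,3-bis(3-methylbut-2-enyl)-4,5-bis(methoxymethoxy)phenyl]propane-1,3-dione (racemic, labile centre) | CC(C)=CCc1c(F)c(C(=O)C(OCOC)C(=O)c2cc(OCOC)c(OCOC)c(CC=C(C)C)c2CC=C(C)C)c(O[Si](C(C)C)(C(C)C)C(C)C)cc1O[Si](C(C)C)(C(C)C)C(C)C | intermediate
23 | potassium enolate of 22 (not isolated) | CC(C)=CCc1c(F)c(C(=O)C(OCOC)=C([O-])c2cc(OCOC)c(OCOC)c(CC=C(C)C)c2CC=C(C)C)c(O[Si](C(C)C)(C(C)C)C(C)C)cc1O[Si](C(C)C)(C(C)C)C(C)C.[K+] | intermediate
24 | 2-[2,3-bis(3-methylbut-2-enyl)-4,5-bis(methoxymethoxy)phenyl]-3-(methoxymethoxy)-8-(3-methylbut-2-enyl)-5,7-bis(triisopropylsilyloxy)chromen-4-one | CC(C)=CCc1c(-c2oc3c(CC=C(C)C)c(O[Si](C(C)C)(C(C)C)C(C)C)cc(O[Si](C(C)C)(C(C)C)C(C)C)c3c(=O)c2OCOC)cc(OCOC)c(OCOC)c1CC=C(C)C | intermediate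
25 | 5,7-dihydroxy-2-[2,3-bis(3-methylbut-2-enyl)-4,5-bis(methoxymethoxy)phenyl]-3-(methoxymethoxy)-8-(3-methylbut-2-enyl)chromen-4-one | CC(C)=CCc1c(-c2oc3c(CC=C(C)C)c(O)cc(O)c3c(=O)c2OCOC)cc(OCOC)c(OCOC)c1CC=C(C)C | intermediate
26 | broussoflavonol G | CC(C)=CCc1c(-c2oc3c(CC=C(C)C)c(O)cc(O)c3c(=O)c2O)cc(O)c(O)c1CC=C(C)C | target

## Step count and least certain steps

Total: 15 steps. Longest linear sequence: 10 steps (12 to 26 through steps 6 to 15). The arms from 4 and from 1 each have 8 steps to the target.

**Step 13 (key step).** The acyl group of ring A lies between fluorine and a bulky silyloxy group and may be twisted out of the ring plane, which weakens its activation of C8a. The diketone enolate is also a weak oxygen nucleophile, so the addition may be slow. If forcing conditions are then needed, a silyl group may be lost from ring A before closure, which would stop the substitution or divert closure through O5. Fallback: the ring is closed one oxidation level earlier, setting out from aldol 21. With dry K2CO3 in DMF, or KN(SiMe3)2 in THF at 0 °C, its secondary alkoxide attacks C8a of a ring A whose ketone is not enolized and therefore fully activating. The same O1–C8a bond forms and gives 2-[2,3-bis(3-methylbut-2-enyl)-4,5-bis(methoxymethoxy)phenyl]-3-(methoxymethoxy)-8-(3-methylbut-2-enyl)-5,7-bis(triisopropylsilyloxy)chroman-4-one F1. Retro-aldol cleavage of the alkoxide is reversible, while the substitution is not. F1 is then dehydrogenated across C2–C3 by enolization with LiN(SiMe3)2 at −78 °C and treatment with N-tert-butylbenzenesulfinimidoyl chloride, which brings the route back at 24.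

**Step 4.** Deprotonation beside fluorine may be slow because the neighbouring silyloxy group screens that position. On warming, the aryllithium may lose LiF to an aryne or suffer a silyl shift from oxygen to carbon. Fallback: the position is marked by electrophilic substitution and not by deprotonation. Setting out from 5, N-bromosuccinimide in MeCN should brominate ortho to fluorine and para to one silyloxy group, the position between the silyloxy groups being shielded, to give 2-bromo-1-fluoro-3,5-bis(triisopropylsilyloxy)benzene F2. Bromine–lithium exchange with n-BuLi at −78 °C, CuBr·SMe2 and then 6 brings the route back at 9.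

**Step 5.** The base may remove a proton from the benzylic and allylic CH2 of the prenyl group in competition with the ring position, and the flanked aryllithium may acylate incompletely. Fallback: both positions beside fluorine are brominated before the alkene is present. Setting out from 5, two equivalents of N-bromosuccinimide give 2,4-dibromo-3-fluoro-1,5-bis(triisopropylsilyloxy)benzene F3. One bromine is exchanged (one equivalent of n-BuLi, −78 °C) and the aryl group is prenylated through copper with 6, giving 1-bromo-2-fluoro-3-(3-methylbut-2-enyl)-4,6-bis(triisopropylsilyloxy)benzene F4. A second bromine–lithium exchange, far faster than any deprotonation of the side chain, and addition of 3 bring the route back at 11.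

**Step 10.** The second coupling takes place at a bromide flanked on both sides and may stall, leading to reduction of the C–Br bond. Some coupling may also occur at the tertiary end of the prenyl unit, and part of the acetal may be lost early, so that the zinc reagent adds to the aldehyde. Fallback: the acetal detour is dropped and a tin reagent is used, which does not add to aldehydes. Setting out from 15, twofold Stille coupling with tributyl(3-methylbut-2-enyl)stannane, Pd2(dba)3, P(t-Bu)3 and CsF in dioxane at 80 °C should give 19 directly, where it rejoins the route; no new compound is made (F0).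

**Step 15.** Acid may close a prenyl group onto a neighbouring free hydroxyl (O7 with the C8 group, O4' with the C3' group) or add methanol to the alkenes. Fallback: the order of the two deprotections is reversed and the acetals are removed without a Brønsted acid. Setting out from 24, ZnBr2 and 1-propanethiol in CH2Cl2 at 0 °C cleave the three methoxymethyl groups by Lewis-acid activation and thiol capture while O7 is still silylated. This gives 3-hydroxy-2-[4,5-dihydroxy-2,3-bis(3-methylbut-2-enyl)phenyl]-8-(3-methylbut-2-enyl)-5,7-bis(triisopropylsilyloxy)chromen-4-one F5. Buffered Bu4NF under argon then removes the silyl groups and brings the route back at 26.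

## Further compounds

F1 | step 13 | 2-[2,3-bis(3-methylbut-2-enyl)-4,5-bis(methoxymethoxy)phenyl]-3-(methoxymethoxy)-8-(3-methylbut-2-enyl)-5,7-bis(triisopropylsilyloxy)chroman-4-one (racemic mixture of diastereomers) | CC(C)=CCc1c(C2Oc3c(CC=C(C)C)c(O[Si](C(C)C)(C(C)C)C(C)C)cc(O[Si](C(C)C)(C(C)C)C(C)C)c3C(=O)C2OCOC)cc(OCOC)c(OCOC)c1CC=C(C)C
F2 | step 4 | 2-bromo-1-fluoro-3,5-bis(triisopropylsilyloxy)benzene | Fc1cc(O[Si](C(C)C)(C(C)C)C(C)C)cc(O[Si](C(C)C)(C(C)C)C(C)C)c1Br
F3 | step 5 | 2,4-dibromo-3-fluoro-1,5-bis(triisopropylsilyloxy)benzene | Fc1c(Br)c(O[Si](C(C)C)(C(C)C)C(C)C)cc(O[Si](C(C)C)(C(C)C)C(C)C)c1Br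
F4 | step 5 | 1-bromo-2-fluoro-3-(3-methylbut-2-enyl)-4,6-bis(triisopropylsilyloxy)benzene | CC(C)=CCc1c(F)c(Br)c(O[Si](C(C)C)(C(C)C)C(C)C)cc1O[Si](C(C)C)(C(C)C)C(C)C
F0 | step 10 | none | none
F5 | step 15 | 3-hydroxy-2-[4,5-dihydroxy-2,3-bis(3-methylbut-2-enyl)phenyl]-8-(3-methylbut-2-enyl)-5,7-bis(triisopropylsilyloxy)chromen-4-one | CC(C)=CCc1c(-c2oc3c(CC=C(C)C)c(O[Si](C(C)C)(C(C)C)C(C)C)cc(O[Si](C(C)C)(C(C)C)C(C)C)c3c(=O)c2O)cc(O)c(O)c1CC=C(C)C
A1 | alternative 1 | 2-[2,3-bis(3-methylbut-2-enyl)-4,5-bis(methoxymethoxy)phenyl]-1,3-dioxolane | COCOc1cc(C2OCCO2)c(CC=C(C)C)c(CC=C(C)C)c1OCOC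
A2 | alternative 1 | 2-[2,3-dibromo-4,5-bis(methoxymethoxy)phenyl]-1,3-dioxolane | COCOc1cc(C2OCCO2)c(Br)c(Br)c1OCOC
A3 | alternative 2 | trans-3-(diethoxymethyl)-4,5-bis(3-methylbut-2-enyl)cyclohex-2-en-1-one (racemic, relative configuration shown) | O=C1C=C(C(OCC)OCC)[C@H](CC=C(C)C)[C@@H](CC=C(C)C)C1
A4 | alternative 2 | 1-(1,1-diethoxy-6-methylhepta-2,5-dien-2-yl)pyrrolidine | CCOC(OCC)C(=CCC=C(C)C)N1CCCC1
A5 | alternative 2 | (E)-7-methylocta-3,6-dien-2-one | CC(=O)/C=C/CC=C(C)C
A6 | alternative 3 | 5,7-dihydroxy-2-[2,3-bis(3-methylbut-2-enyl)-4,5-bis(methoxymethoxy)phenyl]-3-(methoxymethoxy)-8-(3-methylbut-2-enyl)chromen-4-one (identical with 25) | CC(C)=CCc1c(-c2oc3c(CC=C(C)C)c(O)cc(O)c3c(=O)c2OCOC)cc(OCOC)c(OCOC)c1CC=C(C)C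
A7 | alternative 3 | 2-[2,3-bis(3-methylbut-2-enyl)-4,5-bis(methoxymethoxy)phenyl]-3-(methoxymethoxy)-6-(4-methylpent-3-enyl)pyran-4-one | CC(C)=CCCc1cc(=O)c(OCOC)c(-c2cc(OCOC)c(OCOC)c(CC=C(C)C)c2CC=C(C)C)o1
A8 | alternative 3 | bis(2,4,6-trichlorophenyl) malonate | O=C(CC(=O)Oc1c(Cl)cc(Cl)cc1Cl)Oc1c(Cl)cc(Cl)cc1Cl
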